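The 18-membered bis(bibenzyl) carries its carbinol carbon on ring A (the 3,4-dihydroxy-5-aryloxyphenyl ring), next to the CH2 on ring D (the meta-linked ring). ArA-CH(OH)-CH2-ArD is the product pattern of a [1,2]-Wittig shift of the ether ArA-CH(M)-O-CH2-ArD, so one disconnection removes the CH-CH2 bond, the 18-membered ring and the (S) centre.
The precursor is the racemic 19-membered dibenzyl ether with SnBu3 on the ring-A benzylic carbon. Tin-lithium exchange places the carbanion there, and a chiral bis(oxazoline) on lithium selects the face.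
The 19-membered ring is closed at the B/C bridge by ring-closing metathesis of two styrenes, then diimide. The stannyl ether is made before that, bimolecularly under acid catalysis, from the A/B alpha-hydroxystannane and the C/D benzylic trichloroacetimidate. A benzylic halide cannot coexist with Bu3SnLi, and the alkoxide of a benzylic alpha-hydroxystannane would decay faster than a macro-Williamson closure could run.
The halves come from two SNAr reactions: ketal-protected methyl gallate on 4-fluorobenzaldehyde (A/B), and 3-hydroxybenzyl alcohol on 3-benzyloxy-2-fluorobenzaldehyde (C/D). The ring-A catechol is a diphenylmethylene ketal (one step, no acidic OCH2Ph) and the ring-C phenol a benzyl ether, and one neutral hydrogenolysis removes both.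
Ring order: benzodioxole (temporary, step 1), 19-membered macrocycle (step 13), 18-membered macrocycle by contraction (step 15).

Key step: step 15

Assumption: the enantiomer of the bis(oxazoline) that leads to the (S)-carbinol cannot be derived with certainty, so the (S,S)-ligand is written and its commercial (R,R)-antipode is used if the first run shows the opposite sense.

Step 1
Reactants: 1 methyl gallate
Product: 2 methyl 7-hydroxy-2,2-diphenyl-1,3-benzodioxole-5-carboxylate
Conditions: Ph2CCl2 (1.3 equiv), Ph2O, 175 °C
Reagents that add atoms: dichlorodiphenylmethane, ClC(Cl)(c1ccccc1)c1ccccc1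
Why: Ketalisation of a catechol with a gem-dichloride, in which only two vicinal hydroxyls can span the five-membered dioxole and the two possible pairs are equivalent by symmetry, so exactly one phenol is left free.

Step 2
Reactants: 2 methyl 7-hydroxy-2,2-diphenyl-1,3-benzodioxole-5-carboxylate; 3 4-fluorobenzaldehyde
Product: 4 methyl 7-(4-formylphenoxy)-2,2-diphenyl-1,3-benzodioxole-5-carboxylate
Conditions: K2CO3, DMF, 120 °C
Reagents that add atoms: none
Why: Nucleophilic aromatic substitution (SNAr), in which the para-formyl group activates the fluoride towards the phenoxide of 2 while ketal and methyl ester tolerate K2CO3.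

Step 3
Reactants: 4 methyl 7-(4-formylphenoxy)-2,2-diphenyl-1,3-benzodioxole-5-carboxylate
Product: 5 methyl 7-(4-vinylphenoxy)-2,2-diphenyl-1,3-benzodioxole-5-carboxylate
Conditions: Ph3PCH3Br, KOtBu, THF, 0 °C
Reagents that add atoms: methyltriphenylphosphonium bromide, C[P+](c1ccccc1)(c1ccccc1)c1ccccc1.[Br-]
Why: Wittig methylenation, in which the non-stabilised ylide consumes the aldehyde far faster than it touches the aryl ester at 0 °C.

Step 4
Reactants: 5 methyl 7-(4-vinylphenoxy)-2,2-diphenyl-1,3-benzodioxole-5-carboxylate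
Product: 6 [7-(4-vinylphenoxy)-2,2-diphenyl-1,3-benzodioxol-5-yl]methanol
Conditions: LiAlH4, THF, 0 °C
Reagents that add atoms: none
Why: Hydride reduction of the ester to the primary alcohol, to which styrene, ketal and diaryl ether are inert.

Step 5
Reactants: 6 [7-(4-vinylphenoxy)-2,2-diphenyl-1,3-benzodioxol-5-yl]methanol
Product: 7 7-(4-vinylphenoxy)-2,2-diphenyl-1,3-benzodioxole-5-carbaldehyde
Conditions: activated MnO2, CH2Cl2, rt
Reagents that add atoms: none
Why: MnO2 oxidation of an electron-rich benzylic alcohol stops at the aldehyde and leaves the styrene alone.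

Step 6
Reactants: 8 2-fluoro-3-methoxybenzaldehyde
Product: 9 2-fluoro-3-hydroxybenzaldehyde
Conditions: BBr3, CH2Cl2, -78 to 0 °C; H2O
Reagents that add atoms: none
Why: Lewis-acid cleavage of the aryl methyl ether, done at the outset because no demethylation at the end of the route would spare the benzylic carbinol.

Step 7
Reactants: 9 2-fluoro-3-hydroxybenzaldehyde
Product: 10 3-(benzyloxy)-2-fluorobenzaldehyde
Conditions: BnBr, K2CO3, DMF, rt
Reagents that add atoms: benzyl bromide, BrCc1ccccc1
Why: Williamson etherification of the phenoxide installs a group that survives base, hydride and organometallic reagents and leaves by hydrogenolysis.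

Step 8
Reactants: 10 3-(benzyloxy)-2-fluorobenzaldehyde; 11 3-hydroxybenzyl alcohol
Product: 12 3-(benzyloxy)-2-[3-(hydroxymethyl)phenoxy]benzaldehyde
Conditions: K2CO3, DMAc, 110 °C
Reagents that add atoms: none
Why: SNAr at the fluoride activated by the ortho-formyl group, chemoselective because K2CO3 deprotonates only the phenol of 11 and leaves its benzylic alcohol untouched.

Step 9
Reactants: 12 3-(benzyloxy)-2-[3-(hydroxymethyl)phenoxy]benzaldehyde
Product: 13 {3-[2-(benzyloxy)-6-vinylphenoxy]phenyl}methanol
Conditions: Ph3PCH3Br (2.5 equiv), KOtBu (2.4 equiv), THF, 0 °C to rt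
Reagents that add atoms: methyltriphenylphosphonium bromide, C[P+](c1ccccc1)(c1ccccc1)c1ccccc1.[Br-]
Why: Wittig methylenation, with the excess ylide covering the free hydroxyl, which is returned unchanged on work-up.

Step 10
Reactants: 13 {3-[2-(benzyloxy)-6-vinylphenoxy]phenyl}methanol
Product: 14 3-[2-(benzyloxy)-6-vinylphenoxy]benzyl 2,2,2-trichloroacetimidate
Conditions: Cl3CCN, DBU (10 mol%), CH2Cl2, 0 °C
Reagents that add atoms: trichloroacetonitrile, N#CC(Cl)(Cl)Cl
Why: Base-catalysed addition of a primary alcohol to trichloroacetonitrile (imidate formation) turns the ring-D CH2OH into an electrophile that is switched on only by acid.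

Step 11
Reactants: 7 7-(4-vinylphenoxy)-2,2-diphenyl-1,3-benzodioxole-5-carbaldehyde
Product: 15 rac-[7-(4-vinylphenoxy)-2,2-diphenyl-1,3-benzodioxol-5-yl](tributylstannyl)methanol
Conditions: Bu3SnH, LDA, THF, 0 °C; then 7, -78 °C; aq NH4Cl at -78 °C, cold work-up, used crude at once
Reagents that add atoms: tributyltin hydride (used as Bu3SnLi), CCCC[SnH](CCCC)(CCCC)
Why: 1,2-Addition of a stannyl anion to an aldehyde gives the alpha-hydroxystannane, and its new centre is formed racemic without consequence because it is erased in step 15.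

Step 12
Reactants: 15 rac-[7-(4-vinylphenoxy)-2,2-diphenyl-1,3-benzodioxol-5-yl](tributylstannyl)methanol; 14 3-[2-(benzyloxy)-6-vinylphenoxy]benzyl 2,2,2-trichloroacetimidate
Product: 16 rac-tributyl{[7-(4-vinylphenoxy)-2,2-diphenyl-1,3-benzodioxol-5-yl]({3-[2-(benzyloxy)-6-vinylphenoxy]benzyl}oxy)methyl}stannane (acyclic alpha-stannyl dibenzyl ether, two styrenes)
Conditions: 14 (1.5 equiv), TMSOTf (5 mol%), 4 Å MS, CH2Cl2/cyclohexane, -30 to 0 °C; Et3N quench; Et3N-deactivated silica
Reagents that add atoms: none
Why: Acid-catalysed O-benzylation with a trichloroacetimidate, the usual way to etherify base-labile alpha-metallated carbinols, avoids the alkoxide of 15 (which would revert to 7 and stannyl anion or shift tin from C to O), and run bimolecularly at high concentration the alcohol should outrun imidate rearrangement and attack on the styrenes.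

Step 13
Reactants: 16 acyclic alpha-stannyl dibenzyl ether diene
Product: 17 rac-19-membered alpha-tributylstannyl dibenzyl ether with a B/C stilbene bridge (E/Z mixture)
Conditions: Grubbs second-generation catalyst (10 mol%), CH2Cl2 (1 mM, slow addition), reflux
Reagents that add atoms: none
Why: Ring-closing metathesis of two terminal styrenes is driven by loss of ethene and by the low reactivity of the stilbene formed, while high dilution favours the ring, the stannane, ethers and ketal are inert to the ruthenium carbene, and the alkene geometry is irrelevant.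

Step 14
Reactants: 17 19-membered stilbene stannane
Product: 18 rac-19-membered alpha-tributylstannyl dibenzyl ether (ring-A catechol as diphenylmethylene ketal, ring-C phenol as benzyl ether, saturated B/C bridge)
Conditions: 2-nitrobenzenesulfonylhydrazide (NBSH, excess, in portions), Et3N, CH2Cl2, rt
Reagents that add atoms: none
Why: Diimide reduction (concerted syn transfer of two hydrogens from HN=NH) saturates the stilbene without metal catalyst or free acid, so the C-Sn bond, the O-benzyl group and the ketal, all at risk under catalytic hydrogenation, should persist.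

Step 15
Reactants: 18 rac-19-membered alpha-tributylstannyl dibenzyl ether
Product: 20 (S)-carbinol macrocycle (18-membered; ring-A diphenylmethylene ketal, ring-C O-benzyl), via ring-A benzylic organolithium 19 (not isolated)
Conditions: (S,S)-iPr-box (CMe2-bridged, 1.3 equiv), n-BuLi (1.05 equiv), Et2O/toluene, -78 °C, premixed; then 18, -78 to -45 °C; aq NH4Cl
Reagents that add atoms: none
Why: Proposed new method: n-BuLi adds to tin, the stannate expels Bu4Sn and leaves the ring-A alpha-alkoxybenzyllithium 19, whose O-CH2(ring D) bond then breaks homolytically to a lithium ketyl and a ring-D benzyl radical that recombine at the former carbanion carbon ([1,2]-Wittig rearrangement). The closest known reactions are the tin-lithium-triggered [1,2]-Wittig shift of acyclic alpha-stannyl benzyl ethers and the alkyllithium/bis(oxazoline)-mediated enantioselective rearrangement of acyclic dibenzyl ethers, and what is new is the use on a macrocycle as a ring contraction. The 18-membered ring closes by a 1,2-shift of the ring-D CH2 from the endocyclic oxygen to the adjacent ring carbon (19 to 18, the oxygen becoming the exocyclic hydroxyl), and because both radical centres stay tied together through rings B and C they cannot diffuse apart, so recombination should beat escape. The single new stereocentre is controlled by the C2-symmetric ligand on lithium: 19 is a configurationally labile benzylic organolithium, so both enantiomers of 18 feed the same pair of rapidly interconverting ligand complexes, and the faster-rearranging one, with the ligand still bound at the ketyl oxygen during recombination, sets (S). The step needs site selectivity for the ring-A benzylic carbon although the ring-D OCH2 and the remaining ArOCH2Ph are more acidic, and this is secured by the position of tin, by exchange outrunning deprotonation at -78 °C with only 1.05 equiv of n-BuLi, and by the ketal on ring A, which has no benzylic hydrogen.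

Step 16
Reactants: 20 (S)-carbinol macrocycle
Product: 21 CNP0333307.1, the (S)-configured target
Conditions: H2 (1 atm), 10% Pd/C, EtOAc/THF, rt, stopped after uptake of 3 equiv H2
Reagents that add atoms: none
Why: Catalytic hydrogenolysis cleaves the aryl benzyl ether and the doubly benzylic ketal under neutral aprotic conditions, where the unactivated secondary carbinol is a poor leaving group (as in the debenzylation of catechol-type arylethanolamines) and no acid or base is present to racemise the centre through a quinone methide.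

Compound list
1 | methyl gallate | COC(=O)c1cc(O)c(O)c(O)c1 | starting material
2 | methyl 7-hydroxy-2,2-diphenyl-1,3-benzodioxole-5-carboxylate | COC(=O)c1cc(O)c2OC(c3ccccc3)(c3ccccc3)Oc2c1 | intermediate
3 | 4-fluorobenzaldehyde | O=Cc1ccc(F)cc1 | starting material
4 | methyl 7-(4-formylphenoxy)-2,2-diphenyl-1,3-benzodioxole-5-carboxylate | COC(=O)c1cc(Oc3ccc(C=O)cc3)c2OC(c3ccccc3)(c3ccccc3)Oc2c1 | intermediate
5 | methyl 7-(4-vinylphenoxy)-2,2-diphenyl-1,3-benzodioxole-5-carboxylate | COC(=O)c1cc(Oc3ccc(C=C)cc3)c2OC(c3ccccc3)(c3ccccc3)Oc2c1 | intermediate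
6 | [7-(4-vinylphenoxy)-2,2-diphenyl-1,3-benzodioxol-5-yl]methanol | OCc1cc(Oc3ccc(C=C)cc3)c2OC(c3ccccc3)(c3ccccc3)Oc2c1 | intermediate
7 | 7-(4-vinylphenoxy)-2,2-diphenyl-1,3-benzodioxole-5-carbaldehyde | O=Cc1cc(Oc3ccc(C=C)cc3)c2OC(c3ccccc3)(c3ccccc3)Oc2c1 | intermediate
8 | 2-fluoro-3-methoxybenzaldehyde | COc1cccc(C=O)c1F | starting material
9 | 2-fluoro-3-hydroxybenzaldehyde | Oc1cccc(C=O)c1F | intermediate
10 | 3-(benzyloxy)-2-fluorobenzaldehyde | O=Cc1cccc(OCc2ccccc2)c1F | intermediate
11 | 3-hydroxybenzyl alcohol | OCc1cccc(O)c1 | starting material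
12 | 3-(benzyloxy)-2-[3-(hydroxymethyl)phenoxy]benzaldehyde | O=Cc1cccc(OCc2ccccc2)c1Oc1cccc(CO)c1 | intermediate
13 | {3-[2-(benzyloxy)-6-vinylphenoxy]phenyl}methanol | C=Cc1cccc(OCc2ccccc2)c1Oc1cccc(CO)c1 | intermediate
14 | 3-[2-(benzyloxy)-6-vinylphenoxy]benzyl 2,2,2-trichloroacetimidate | C=Cc1cccc(OCc2ccccc2)c1Oc1cccc(COC(=N)C(Cl)(Cl)Cl)c1 | intermediate
15 | rac-[7-(4-vinylphenoxy)-2,2-diphenyl-1,3-benzodioxol-5-yl](tributylstannyl)methanol | OC(c1cc(Oc3ccc(C=C)cc3)c2OC(c3ccccc3)(c3ccccc3)Oc2c1)[Sn](CCCC)(CCCC)CCCC | intermediate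
16 | rac acyclic alpha-tributylstannyl dibenzyl ether diene | C=Cc1ccc(cc1)Oc1cc(cc2OC(c3ccccc3)(c3ccccc3)Oc12)C(OCc1cccc(Oc2c(C=C)cccc2OCc2ccccc2)c1)[Sn](CCCC)(CCCC)CCCC | intermediate
17 | rac 19-membered alpha-tributylstannyl dibenzyl ether, B/C stilbene (E/Z) | C3(c4ccccc4)(c4ccccc4)Oc1cc2cc(c1O3)Oc1ccc(cc1)C=Cc1cccc(OCc3ccccc3)c1Oc1cccc(c1)COC2[Sn](CCCC)(CCCC)CCCC | intermediate
18 | rac 19-membered alpha-tributylstannyl dibenzyl ether (key-step precursor) | C3(c4ccccc4)(c4ccccc4)Oc1cc2cc(c1O3)Oc1ccc(cc1)CCc1cccc(OCc3ccccc3)c1Oc1cccc(c1)COC2[Sn](CCCC)(CCCC)CCCC | intermediate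
19 | ring-A benzylic organolithium of the 19-membered ether (ligand-bound, configurationally labile) | C3(c4ccccc4)(c4ccccc4)Oc1cc2cc(c1O3)Oc1ccc(cc1)CCc1cccc(OCc3ccccc3)c1Oc1cccc(c1)COC2[Li] | intermediate
20 | (S)-carbinol macrocycle, 18-membered (key-step product) | C3(c4ccccc4)(c4ccccc4)Oc1cc2cc(c1O3)Oc1ccc(cc1)CCc1cccc(OCc3ccccc3)c1Oc1cccc(c1)C[C@@H]2O | intermediate
21 | CNP0333307.1, (S) | Oc1cc2cc(c1O)Oc1ccc(cc1)CCc1cccc(O)c1Oc1cccc(c1)C[C@@H]2O | target

Total step count: 16. Longest linear sequence: 11 (steps 1-5 and 11-16).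

Steps most likely to fail

Step 15 (the labelled step).
- **What may go wrong:** facial discrimination may be weak when the tethered radical pair recombines. A proton may transfer from the ring-D OCH2 or the OCH2Ph group to the carbanion before it rearranges. Exchange may also be sluggish in the weakly coordinating solvent. A moderate enantiomeric excess could be raised by recrystallisation of 20.
- **Fallback:** it uses known chemistry only, sets out from 7 and 13 and comes back at 20. The CH-CH2 bond is made by carbonyl addition and the centre by ketone reduction.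
  - An Appel reaction (PPh3, CCl4) turns 13 into the benzylic chloride F1.
  - Magnesium in 2-MeTHF gives the benzylic Grignard reagent F2, which adds to 7 to give the racemic diene carbinol F3.
  - Dess-Martin oxidation gives the diene ketone F4.
  - Ring-closing metathesis at high dilution gives the 18-membered stilbene ketone F5, and diimide gives the macrocyclic aryl benzyl ketone F6.
  - Asymmetric transfer hydrogenation of the latter with RuCl[(S,S)-TsDPEN](p-cymene) in HCO2H/Et3N should give 20, since it differentiates aryl from alkyl as in other aryl alkyl ketones.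

Step 12.
- **What may go wrong:** 15 may decay before it is alkylated. The electron-rich benzylic stannane may undergo protodestannylation or ionisation under the acid catalyst. The styrenes may suffer cationic attack.
- **Fallback:** it sets out from 7 and 13, comes back at 16 and bypasses step 11 as well. The C-Sn bond is made last, so no hydroxystannane is handled.
  - Acetalisation of 7 with two equivalents of 13 (PPTS, toluene, azeotropic removal of water) gives the bis(benzylic) acetal F7.
  - Acetyl chloride at 0 °C exchanges one alkoxy group for chloride to give the alpha-chloro ether F8, which is used at once.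
  - SN2 displacement of chloride with Bu3SnLi in THF at -78 °C, the standard route from alpha-chloro ethers to alpha-alkoxystannanes, gives 16.

Step 13.
- **What may go wrong:** oligomerisation may compete with ring closure, and the catalyst may be held back by chelation of the ortho-aryloxy benzylidene on ring C.
- **Fallback:** it sets out from 12 and 15, comes back at 18 and also replaces step 14. The saturated bridge is closed directly by a macrocyclic B-alkyl Suzuki coupling.
  - Baeyer-Villiger oxidation of 12 with mCPBA gives the aryl formate F9, and methanolysis (K2CO3, MeOH) gives the phenol F10.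
  - PhNTf2/Et3N sulfonylates only the phenol to give the aryl triflate F11.
  - Cl3CCN/DBU gives the triflate imidate F12.
  - Etherification of 15 as in step 12 gives the stannyl ether triflate F13, which holds a single styrene.
  - 9-BBN adds to that styrene to give the B-alkyl borane F14.
  - Pd(dppf)Cl2, AsPh3 and Cs2CO3 in DMF/THF/H2O at high dilution close the CH2CH2 bridge to give 18.

Further compounds
F1 | step 15 | 1-(benzyloxy)-2-[3-(chloromethyl)phenoxy]-3-vinylbenzene | C=Cc1cccc(OCc2ccccc2)c1Oc1cccc(CCl)c1
F2 | step 15 | {3-[2-(benzyloxy)-6-vinylphenoxy]benzyl}magnesium chloride | C=Cc1cccc(OCc2ccccc2)c1Oc1cccc(C[Mg]Cl)c1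
F3 | step 15 | rac-1-[7-(4-vinylphenoxy)-2,2-diphenyl-1,3-benzodioxol-5-yl]-2-{3-[2-(benzyloxy)-6-vinylphenoxy]phenyl}ethanol | C=Cc1ccc(cc1)Oc1cc(cc2OC(c3ccccc3)(c3ccccc3)Oc12)C(O)Cc1cccc(Oc2c(C=C)cccc2OCc2ccccc2)c1
F4 | step 15 | 1-[7-(4-vinylphenoxy)-2,2-diphenyl-1,3-benzodioxol-5-yl]-2-{3-[2-(benzyloxy)-6-vinylphenoxy]phenyl}ethanone | C=Cc1ccc(cc1)Oc1cc(cc2OC(c3ccccc3)(c3ccccc3)Oc12)C(=O)Cc1cccc(Oc2c(C=C)cccc2OCc2ccccc2)c1
F5 | step 15 | 18-membered stilbene ketone (E/Z) | C3(c4ccccc4)(c4ccccc4)Oc1cc2cc(c1O3)Oc1ccc(cc1)C=Cc1cccc(OCc3ccccc3)c1Oc1cccc(c1)CC2=O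
F6 | step 15 | 18-membered aryl benzyl ketone, saturated bridge | C3(c4ccccc4)(c4ccccc4)Oc1cc2cc(c1O3)Oc1ccc(cc1)CCc1cccc(OCc3ccccc3)c1Oc1cccc(c1)CC2=O
F7 | step 12 | bis{3-[2-(benzyloxy)-6-vinylphenoxy]benzyl} acetal of 7 | C=Cc1ccc(cc1)Oc1cc(cc2OC(c3ccccc3)(c3ccccc3)Oc12)C(OCc1cccc(Oc2c(C=C)cccc2OCc2ccccc2)c1)OCc1cccc(Oc2c(C=C)cccc2OCc2ccccc2)c1
F8 | step 12 | rac alpha-chloro dibenzyl ether diene | C=Cc1ccc(cc1)Oc1cc(cc2OC(c3ccccc3)(c3ccccc3)Oc12)C(Cl)OCc1cccc(Oc2c(C=C)cccc2OCc2ccccc2)c1
F9 | step 13 | 3-(benzyloxy)-2-[3-(hydroxymethyl)phenoxy]phenyl formate | O=COc1cccc(OCc2ccccc2)c1Oc1cccc(CO)c1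
F10 | step 13 | 3-(benzyloxy)-2-[3-(hydroxymethyl)phenoxy]phenol | Oc1cccc(OCc2ccccc2)c1Oc1cccc(CO)c1
F11 | step 13 | 3-(benzyloxy)-2-[3-(hydroxymethyl)phenoxy]phenyl triflate | FC(F)(F)S(=O)(=O)Oc1cccc(OCc2ccccc2)c1Oc1cccc(CO)c1
F12 | step 13 | 3-[2-(benzyloxy)-6-(triflyloxy)phenoxy]benzyl 2,2,2-trichloroacetimidate | FC(F)(F)S(=O)(=O)Oc1cccc(OCc2ccccc2)c1Oc1cccc(COC(=N)C(Cl)(Cl)Cl)c1
F13 | step 13 | rac acyclic alpha-tributylstannyl dibenzyl ether, ring-B styrene and ring-C triflate | C=Cc1ccc(cc1)Oc1cc(cc2OC(c3ccccc3)(c3ccccc3)Oc12)C(OCc1cccc(Oc2c(OS(=O)(=O)C(F)(F)F)cccc2OCc2ccccc2)c1)[Sn](CCCC)(CCCC)CCCC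
F14 | step 13 | B-alkyl-9-BBN adduct of F13 | B1(CCc2ccc(cc2)Oc2cc(cc3OC(c4ccccc4)(c4ccccc4)Oc23)C(OCc2cccc(Oc3c(OS(=O)(=O)C(F)(F)F)cccc3OCc3ccccc3)c2)[Sn](CCCC)(CCCC)CCCC)C2CCCC1CCC2
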